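Read the last line of each earlier run first: it holds the contradiction that sets the estimate for the new flasks.

| setting | ochre | violet | eta | epsilon |
|---|---|---|---|---|
| electrophile | 0.050 M | 0.050 M | 0.050 M | 0.050 M |
| nucleophile | 0.033 M | 0.053 M | 0.0500 M | 0.0750 M |
| remark | run made earlier | run made earlier |  |  |
| time |  |  | 2.5 h | 2.5 h |

- ochre (time / h: electrophile / %, product / %): 0.200: 96, 5; 0.417: 84, 10; 0.667: 77, 13; 1.33: 69, 19; 2.50: 53, 22
- violet (time / h: electrophile / %, product / %): 0.200: 89, 10; 0.417: 83, 16; 0.667: 71, 21; 1.33: 60, 29; 2.50: 41, 41

(each reading ± 2 percentage points)

- the earlier runs were read with a standard deviation of 2 percentage points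
- what has gone from electrophile into another species counts as reacted, even if it can come back

1. part of the electrophile that has reacted at the end, eta
2. part of the electrophile that has reacted at the end, epsilon
3. what raising the concentration of nucleophile from its lowest to its highest value here does to the part of the electrophile that has reacted (changes below 5 percentage points count as none) (it falls / it rises / no change)

**The puzzle.** From ochre to violet at 2.50 h, c(nucleophile) rises by a factor of 1.61 and product by 1.86, but reacted electrophile by 1.26, much less. So the readings point to a second way out for electrophile, one that needs no nucleophile.

**The crossing.** Treat the electrophile's decay as exponential, with a pseudo-first-order constant k: 0.254 /h in ochre, 0.357 /h in violet. A line through both, k = f + s·c(nucleophile), reads s = 5.13 /M/h and f = 0.0845 /h. Their ratio, 0.0165 M, is the charged c(nucleophile) at which the line gives both ways equal parts of k: the crossing concentration. It is a reading and carries the scatter of the runs.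

**The estimate.** Eta and epsilon are both charged above the crossing. The line gives 57.4% reacted in eta and 69.1% in epsilon, a rise of 12 percentage points, beyond the margin. The forecast stood slightly higher, at 58% and 70%, and its answer on the trend was "it rises", in its words “conversion clearly rises”.

**The result.** Eta reaches 57.2% and epsilon 68.6%, and the answer on the trend is "it rises", by 11 points. The way without nucleophile is the passage to dormant form, which holds 20.5% of the electrophile charged in eta at 2.50 h. At that time free nucleophile in eta stands at 0.0137 M, below the crossing, a reading taken on charged amounts, and in epsilon at 0.0244 M, above it.

    electrophile + nucleophile → acid set free + product (k = 0.00230 /M/s)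
    nucleophile + acid set free ⇌ protonated nucleophile, settled at all times (K = 3200 /M)
    electrophile ⇌ dormant form (K = 29.0, k = 3.60 × 10⁻⁵ /s)

**Second flask.** A flask like epsilon but with 0.019 M of nucleophile starts at 1.15 times the crossing, so the line gives 36.6% reacted, with the two ways starting close together. Computed, it reaches 39.9%, with product at 15.3%, less than dormant form at 24.6%, and free nucleophile at 0.00421 M, below the crossing.

The earlier runs and the new flask are calculated with constants of no real substance; the scatter is artificial.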